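A direct plan would diazotise 2-amino-3-bromophenol A1 to the ortho-quinone diazide A3, let the carbene formed from A3 and Rh2(OAc)4 insert into an O–H bond of excess catechol A2 to give 3-bromo-2-(2-hydroxyphenoxy)phenol A4, and brominate A4 twice with NBS by way of the monobromide A5.
Its weakest steps would be:
- the carbene O–H insertion that makes the diaryl ether from A3 and A2: it would have no precedent for a monocyclic halogenated quinone diazide, and azo coupling, Wolff ring contraction and attack at arene carbon would compete;
- the double bromination of A4 at the end: each ring offers positions para and ortho to OH and para to the ether oxygen, so regioisomers and over-bromination would arise in the last step;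
- the removal of the fivefold excess of A2, which would otherwise consume NBS.

The route would rest on a [3+3] disconnection of ring A itself rather than on a union of two arenes. Ring A carries OH at C1, the ether oxygen at C2 and bromine at C4, which is the pattern that a ketone ArO–CH2–CO–CH3 and symmetric 2-bromomalonaldehyde give on double aldol condensation. The ether oxygen would therefore be attached to an sp3 carbon by plain SN2, and one operation would then close ring A and place all three of its substituents by construction. Ring B would arrive with both bromines and its second oxygen from a site-specific lithiation. No carbene insertion and no bromination of a diaryl ether would remain.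

Key step: step 3

Remark: ring A is the 5-bromo-2-hydroxyphenoxy ring, numbered as a phenol (C1–OH, C2–O–aryl, C4–Br); ring B is the 3,4-dibromophenol ring; the target has no stereocentre; 1,2-dibromo-4-methoxybenzene, chloroacetone and 2-bromomalonaldehyde are taken as purchased.

Step 1
Reactants: 1 1,2-dibromo-4-methoxybenzene (3,4-dibromoanisole)
Product: 4 2,3-dibromo-6-methoxyphenol, via aryllithium 2 (not isolated), via aryl boronate 3 (not isolated)
Conditions: 1 and B(OiPr)3 (1.5 equiv), THF, −78 °C, lithium 2,2,6,6-tetramethylpiperidide (LiTMP, 1.3 equiv) added slowly; then AcOH, 30% aq H2O2, 0 °C to rt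
Reagents that add atoms: hydrogen peroxide, OO (gives the phenol oxygen); triisopropyl borate, CC(C)OB(OC(C)C)OC(C)C (its boron and isopropoxy groups are held only in 3 and leave as boric acid and propan-2-ol); lithium 2,2,6,6-tetramethylpiperidide, [Li]N1C(C)(C)CCCC1(C)C (its lithium is held only in 2)
Why: Directed ortho-lithiation with in situ borate trapping, then oxidation of the aryl–boron bond: the hydrogen flanked by OMe and Br is the most acidic, the amide base does not exchange bromine, trapping as the anion forms should forestall loss of LiBr to an aryne and halogen dance, and the acidic peroxide oxidation moves the aryl group from boron to oxygen at the same carbon without base-induced loss of boron; no stereocentre is formed.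

Step 2
Reactants: 4 2,3-dibromo-6-methoxyphenol; 5 chloroacetone
Product: 6 1-(2,3-dibromo-6-methoxyphenoxy)propan-2-one
Conditions: 5 (1.3 equiv), K2CO3 (1.5 equiv), DMF, 50 °C
Reagents that add atoms: none
Why: Williamson ether synthesis (SN2) on an α-chloro ketone, an electrophile activated enough that the doubly ortho-substituted phenoxide of 4 should still alkylate on oxygen; no stereocentre is formed.

Step 3
Reactants: 6 1-(2,3-dibromo-6-methoxyphenoxy)propan-2-one; 7 2-bromomalonaldehyde
Product: 10 4-bromo-2-(2,3-dibromo-6-methoxyphenoxy)phenol, via open-chain adduct 8 (not isolated), via cyclohexadienone 9 (not isolated)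
Conditions: 7 (1.3 equiv), NaOH (3.5 equiv), EtOH–H2O (3:1), rt then 50 °C; then 1 M HCl to pH 3
Reagents that add atoms: none
Why: This is a base-mediated [3+3] cyclocondensation (double aldol condensation): the enolate at the aryloxy-bearing CH2 of 6 adds to one formyl group of 7 and water is lost to give open-chain adduct 8, the methyl-ketone enolate of 8 then adds to the remaining formyl group, and loss of the second water gives dienone 9, whose enolisation to the phenol makes the sequence irreversible. The closest known reaction type is the cyclocondensation of 2-substituted malonaldehydes with ketones that carry two enolisable α-carbons (the para-nitrophenol synthesis from sodium nitromalonaldehyde; the vinamidinium benzannulation is its amine variant), applied here to bromomalonaldehyde and an aryloxyacetone. Ring A is closed by a 6-(enolendo)-exo-trig aldol addition that forms C5–C6 after the intermolecular condensation has formed C2–C3, so that the ketone carbon becomes C1–OH, the aryloxy carbon becomes C2 and the bromine-bearing central carbon of 7 becomes C4, para to the hydroxyl. No stereocentre is formed. No regiochemical choice arises, because 7 is symmetric and both α-carbons of 6 must react whichever reacts first. The step needs condensation to outrun bromine transfer from 7 and self-condensation of 6, which the excess hydroxide should secure by holding 7 as its enolate (no longer a bromonium donor, and present in excess over the ketone enolate), while the aryl bromides and the methyl ether of ring B are inert to aqueous alkali at this temperature.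

Step 4
Reactants: 10 4-bromo-2-(2,3-dibromo-6-methoxyphenoxy)phenol
Product: 12 3,4-dibromo-2-(5-bromo-2-hydroxyphenoxy)phenol, via bis(dibromoboryl) ether 11 (not isolated)
Conditions: BBr3 (3.5 equiv), CH2Cl2, −78 °C to rt; then H2O, 0 °C
Reagents that add atoms: boron tribromide, BrB(Br)Br (its boron and bromine are held only in 11 and leave as boric acid and HBr on hydrolysis)
Why: Lewis-acid demethylation of an aryl methyl ether with BBr3 (bromide attacks the methyl group of the O–B adduct by SN2), a reaction that leaves diaryl ether C–O bonds and aryl C–Br bonds untouched at or below room temperature; no stereocentre is formed.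

Compound list
1 | 1,2-dibromo-4-methoxybenzene (3,4-dibromoanisole) | COc1ccc(Br)c(Br)c1 | starting material
2 | (2,3-dibromo-6-methoxyphenyl)lithium (not isolated) | COc1ccc(Br)c(Br)c1[Li] | intermediate
3 | diisopropyl (2,3-dibromo-6-methoxyphenyl)boronate (not isolated) | COc1ccc(Br)c(Br)c1B(OC(C)C)OC(C)C | intermediate
4 | 2,3-dibromo-6-methoxyphenol | COc1ccc(Br)c(Br)c1O | intermediate
5 | chloroacetone (1-chloropropan-2-one) | CC(=O)CCl | starting material
6 | 1-(2,3-dibromo-6-methoxyphenoxy)propan-2-one | CC(=O)COc1c(OC)ccc(Br)c1Br | intermediate
7 | 2-bromomalonaldehyde (2-bromopropanedial) | O=CC(Br)C=O | starting material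
8 | 5-bromo-3-(2,3-dibromo-6-methoxyphenoxy)-6-hydroxyhexa-3,5-dien-2-one (enol form of the mono-condensation product, present as its sodium enolate, double-bond geometry not fixed; not isolated) | CC(=O)C(Oc1c(OC)ccc(Br)c1Br)=CC(Br)=CO | intermediate
9 | 4-bromo-2-(2,3-dibromo-6-methoxyphenoxy)cyclohexa-2,4-dien-1-one (keto tautomer of 10; not isolated) | O=C1CC=C(Br)C=C1Oc1c(OC)ccc(Br)c1Br | intermediate
10 | 4-bromo-2-(2,3-dibromo-6-methoxyphenoxy)phenol | COc1ccc(Br)c(Br)c1Oc1cc(Br)ccc1O | intermediate
11 | 1,2-dibromo-3-[5-bromo-2-(dibromoboranyloxy)phenoxy]-4-(dibromoboranyloxy)benzene (not isolated) | BrB(Br)Oc1ccc(Br)cc1Oc1c(OB(Br)Br)ccc(Br)c1Br | intermediate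
12 | 3,4-dibromo-2-(5-bromo-2-hydroxyphenoxy)phenol (achiral) | Oc1ccc(Br)cc1Oc1c(O)ccc(Br)c1Br | target

Total step count: 4. Longest linear sequence: 4 steps (1 → 4 → 6 → 10 → 12).

Steps most likely to fail

Step 3 (key step). The first aldol addition to the fully ionised malonaldehyde may be too slow, so that self-condensation of ketone 6 or loss of bromine from 7 takes over and ring A is not closed. The enol oxygen may also displace bromide after the first aldol addition and close a five-membered oxygen ring instead (Feist–Benary-type closure). The fallback would set out from phenol 4 and come back to the route at 10. Nucleophilic aromatic substitution of 4 on purchased 4-bromo-2-fluorobenzaldehyde (K2CO3, DMF, 90 °C) would give 4-bromo-2-(2,3-dibromo-6-methoxyphenoxy)benzaldehyde F1. Baeyer–Villiger (Dakin-type) oxidation with mCPBA in CH2Cl2 would give 4-bromo-2-(2,3-dibromo-6-methoxyphenoxy)phenyl formate F2, and methanolysis (K2CO3, MeOH) would give 10.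

Step 1. The aryllithium may lose LiBr to an aryne or pass bromine on to a neighbouring molecule before the borate traps it, or the hindered boronate may exchange boron for hydrogen before it is oxidised. The fallback would replace starting material 1, so it would set out from no compound of the route but from purchased 2-bromo-6-methoxyphenol, and it would come back at 4. Acetylation (Ac2O, pyridine) would give 2-bromo-6-methoxyphenyl acetate F3. Electrophilic bromination para to the methoxy group (Br2, AcOH, rt) would give 2,3-dibromo-6-methoxyphenyl acetate F4, and deacetylation (K2CO3, MeOH) would give 4.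

Step 2. O-Alkylation of the doubly ortho-substituted phenoxide may be slower than base-induced self-condensation of chloroacetone. The fallback would set out from 4 and come back at 6. Alkylation with 3-chloro-2-methylpropene, which cannot enolise (K2CO3, DMF, 60 °C), would give 1,2-dibromo-4-methoxy-3-[(2-methylprop-2-en-1-yl)oxy]benzene F5, and ozonolysis (O3, CH2Cl2–MeOH, −78 °C; then Me2S) would give ketone 6.

Further compounds
F1 | step 3 | 4-bromo-2-(2,3-dibromo-6-methoxyphenoxy)benzaldehyde | COc1ccc(Br)c(Br)c1Oc1cc(Br)ccc1C=O
F2 | step 3 | 4-bromo-2-(2,3-dibromo-6-methoxyphenoxy)phenyl formate | COc1ccc(Br)c(Br)c1Oc1cc(Br)ccc1OC=O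
F3 | step 1 | 2-bromo-6-methoxyphenyl acetate | COc1cccc(Br)c1OC(C)=O
F4 | step 1 | 2,3-dibromo-6-methoxyphenyl acetate | COc1ccc(Br)c(Br)c1OC(C)=O
F5 | step 2 | 1,2-dibromo-4-methoxy-3-[(2-methylprop-2-en-1-yl)oxy]benzene | COc1ccc(Br)c(Br)c1OCC(C)=C
A1 | direct plan | 2-amino-3-bromophenol | Nc1c(O)cccc1Br
A2 | direct plan | catechol (benzene-1,2-diol) | Oc1ccccc1O
A3 | direct plan | 5-bromo-6-diazocyclohexa-2,4-dien-1-one | O=C1C=CC=C(Br)C1=[N+]=[N-]
A4 | direct plan | 3-bromo-2-(2-hydroxyphenoxy)phenol | Oc1ccccc1Oc1c(O)cccc1Br
A5 | direct plan | 3-bromo-2-(5-bromo-2-hydroxyphenoxy)phenol | Oc1ccc(Br)cc1Oc1c(O)cccc1Br
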